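The data stem from a simulated flask for an exercise; scatter was added.

The alder run, with 0.50 equiv of second substrate, had made 29.5% target at 0.667 min; the larch run, with 0.75 equiv, had made 22.7%, so the run with more second substrate is the slower.

in all of them: starting material 0.12 M; enzyme 0.091 mol%
- alder: second substrate 0.50 equiv; protic impurity 0.024 M; run made earlier
- larch: second substrate 0.75 equiv; protic impurity 0.024 M; run made earlier
- flask: second substrate 1.00 equiv; protic impurity 0.0240 M

| run | time / min | target / % | starting material / % |
|---|---|---|---|
| alder | 0.667 | 29.5 | 70.5 |
| alder | 1.33 | 54.6 | 44.9 |
| alder | 2.00 | 74.6 | 26.0 |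
| alder | 3.00 | 92.5 | 7.4 |
| alder | 4.00 | 99.2 | 1.7 |
| alder | 5.00 | 100.2 | 0.3 |
| larch | 0.667 | 22.7 | 77.3 |
| larch | 1.33 | 42.1 | 57.8 |
| larch | 2.00 | 59.9 | 40.3 |
| larch | 3.00 | 79.2 | 19.7 |
| larch | 4.00 | 91.7 | 7.4 |
| larch | 5.00 | 97.9 | 1.9 |

(scatter of a reading: 0.3 percentage points)

- apparent order in second substrate when 5.0% of the starting material are converted (percent change of the rate of making target for one percent more second substrate charged)

- the earlier runs were read with a standard deviation of 0.3 percentage points

Turn each first reading into a time: at that early average pace the whole charge would take 2.26 min in alder and 2.94 min in larch. Assume these times lie on a straight line in the second substrate charged; two points can't test that. Carried to the flask's 1.00 equiv, the line splits the flask's time in two: a bare time of 0.906 min and a held time of 2.71 min, which grows with the charge. One percent more second substrate adds one percent to the held time, so the order is minus the hold-up share, the held time over the sum of both times. I get 0.749, so minus that, nearer minus one than zero since the held time is the longer.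

The forecast differs from mine: it gives −0.8, and of its step to the flask it says: “This extrapolation is uncertain.”

The flask gives −0.81.

    starting material + enzyme ⇌ complex A (K = 22.0 /M, k = 2.70 × 10⁵ /M/min)
    complex A → enzyme + target (k = 2500 /min)
    second substrate + enzyme ⇌ complex B (K = 130 /M, k = 3.50 × 10⁵ /M/min)
    complex B → enzyme + second product (k = 140 /min)
    second substrate + protic impurity → quenched substrate (k = 5.60 /M/min)

At 1.82 min the flask's second substrate enters complex B 63 times faster, forward step alone, than it turns into quenched substrate. Earlier, at 0.181 min, when 5.0% of the flask's starting material are converted, complex B, the resting state, is 82.2% of the catalyst, against a hold-up share of 74.9%. With twice the second substrate, the hold-up share puts the time to that conversion at 1.75 times the flask's, and that run takes 1.81 times.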